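**Retrosynthetic overview**

- Unit A is the 7-hydroxyflavanone half and unit B the 5,7-dihydroxyflavanone half. The plan rests on the pyran ring of unit A. Its bonds O1(A)–C2(A) and C3(A)–C4(A) lie on either side of the C2(A)–C3(A) pair, so cutting both leaves the oxadiene O1–C8a–C4a–C4 (an ortho-quinone methide of a resorcinol aldehyde) and an (E)-styrene C2(A)=C3(A) attached to C3(B).
- C4(A) enters as a methyl ether, through the α-methoxy quinone methide released from the salicylaldehyde dimethyl acetal by a chiral BINOL phosphoric-acid-type catalyst. DDQ then takes it to the ketone, and the five benzyl ethers are removed last.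
- The pyran ring of unit B is made first by the same cycloaddition, from the phloroglucinol aldehyde acetal and silyl-protected (E)-4-benzyloxycinnamyl alcohol. Its CH2O arm becomes the (E)-styryl group by Julia–Kocienski olefination, with the sulfone placed on the flavan.
- C4(B) is raised to the ketone before the key step. A 5,7-dialkoxy-4-methoxyflavan would ionise under the acid, and its phloroglucinol ring would compete with the styrene for the quinone methide. The flavanone has neither problem.
- Ring order: pyran ring of unit B (step 6), then pyran ring of unit A (step 15). Both halves are (2S,3R).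

Key step: step 15

Assumption: the (R)-catalyst is taken to deliver the (2S) series in step 6 (otherwise its enantiomer is used), the catalyst enantiomer in step 15 is the one that gives the configuration drawn, and the C4 ether and carbinol centres are drawn as the expected all-trans isomers, although either C4 epimer converges on the same ketone.

**Step 1**
Reactants: 1 2,4,6-trihydroxybenzaldehyde
Product: 2 4,6-bis(benzyloxy)-2-hydroxybenzaldehyde
Conditions: BnBr (2.05 equiv), K2CO3 (2.1 equiv), DMF, 0 °C to rt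
Reagents that add atoms: benzyl bromide, BrCc1ccccc1
Why: Williamson etherification, in which the hydroxyl that stays chelated to the formyl oxygen is the least acidic and least nucleophilic, so two equivalents of benzyl bromide stop at the 4,6-diether.

**Step 2**
Reactants: 2 4,6-bis(benzyloxy)-2-hydroxybenzaldehyde
Product: 3 3,5-bis(benzyloxy)-2-(dimethoxymethyl)phenol (dimethyl acetal of 2)
Conditions: HC(OMe)3 (5 equiv), MeOH, p-TsOH·H2O (1 mol %), rt; Et3N quench, evaporation, used crude
Reagents that add atoms: trimethyl orthoformate, COC(OC)OC; methanol, CO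
Why: Acid-catalysed acetalisation in which the orthoformate consumes the water formed, and neutralisation before evaporation keeps the labile ortho-hydroxy acetal from losing methanol prematurely.

**Step 3**
Reactants: 4 (E)-4-hydroxycinnamic acid
Product: 5 benzyl (E)-3-[4-(benzyloxy)phenyl]prop-2-enoate
Conditions: BnBr (2.2 equiv), K2CO3 (2.5 equiv), DMF, 60 °C
Reagents that add atoms: benzyl bromide, BrCc1ccccc1
Why: Williamson etherification and carboxylate alkylation in one pot, with no effect on the (E)-alkene.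

**Step 4**
Reactants: 5 benzyl (E)-3-[4-(benzyloxy)phenyl]prop-2-enoate
Product: 6 (E)-3-[4-(benzyloxy)phenyl]prop-2-en-1-ol
Conditions: i-Bu2AlH (2.5 equiv), CH2Cl2, −78 to 0 °C; aq potassium sodium tartrate
Reagents that add atoms: none
Why: 1,2-Reduction of an α,β-unsaturated ester by i-Bu2AlH, which leaves the conjugated alkene and the aryl benzyl ether untouched.

**Step 5**
Reactants: 6 (E)-3-[4-(benzyloxy)phenyl]prop-2-en-1-ol
Product: 7 {[(E)-3-[4-(benzyloxy)phenyl]prop-2-en-1-yl]oxy}(tert-butyl)diphenylsilane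
Conditions: TBDPSCl (1.1 equiv), imidazole (2 equiv), CH2Cl2, rt
Reagents that add atoms: tert-butyl(chloro)diphenylsilane, CC(C)(C)[Si](Cl)(c1ccccc1)c1ccccc1
Why: Silylation of a primary alcohol, with the tert-butyldiphenylsilyl ether chosen because it resists the Brønsted acid of step 6 and is a poor leaving group, so the cinnamyl position should not ionise.

**Step 6**
Reactants: 3 3,5-bis(benzyloxy)-2-(dimethoxymethyl)phenol; 7 {[(E)-3-[4-(benzyloxy)phenyl]prop-2-en-1-yl]oxy}(tert-butyl)diphenylsilane
Product: 9 (2S,3S,4S)-5,7-bis(benzyloxy)-2-[4-(benzyloxy)phenyl]-3-{[(tert-butyldiphenylsilyl)oxy]methyl}-4-methoxychroman, via unit B methoxy quinone methide 8 (not isolated)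
Conditions: (R)-3,3'-bis(2,4,6-triisopropylphenyl)-BINOL N-triflylphosphoramide (5 mol %), 7 (1.5 equiv), 5 Å MS, PhMe, −20 °C, slow addition of 3; Et3N quench
Reagents that add atoms: none
Why: Inverse-demand hetero-Diels–Alder reaction of an ortho-quinone methide, in which the acid expels methanol from 3 and the hydrogen-bonded oxadiene 8 bonds through its methide carbon to the CH2-bearing alkene carbon and through its oxygen to the benzylic carbon, so that the (E)-alkene fixes 2,3-trans, the endo aryl group fixes 2,4-cis, and the chiral pocket of the catalyst selects the alkene face and with it the absolute (2S) series.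

**Step 7**
Reactants: 9 (2S,3S,4S)-5,7-bis(benzyloxy)-2-[4-(benzyloxy)phenyl]-3-{[(tert-butyldiphenylsilyl)oxy]methyl}-4-methoxychroman
Product: 10 [(2S,3S,4S)-5,7-bis(benzyloxy)-2-[4-(benzyloxy)phenyl]-4-methoxychroman-3-yl]methanol
Conditions: Bu4NF (1.2 equiv), THF, 0 °C to rt
Reagents that add atoms: none
Why: Fluoride-induced desilylation, which is basic and therefore harmless to the acid-labile C4 methyl ether.

**Step 8**
Reactants: 10 [(2S,3S,4S)-5,7-bis(benzyloxy)-2-[4-(benzyloxy)phenyl]-4-methoxychroman-3-yl]methanol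
Product: 11 5-({[(2S,3S,4S)-5,7-bis(benzyloxy)-2-[4-(benzyloxy)phenyl]-4-methoxychroman-3-yl]methyl}sulfanyl)-1-phenyl-1H-tetrazole
Conditions: PPh3, DIAD, THF, 0 °C; then 10; then 1-phenyl-1H-tetrazole-5-thiol, 0 °C to rt
Reagents that add atoms: 1-phenyl-1H-tetrazole-5-thiol, Sc1nnnn1-c1ccccc1
Why: Mitsunobu thioetherification of a primary alcohol, with the acidic thiol added last to the preformed betaine and alcohol so that the medium never becomes acidic enough to exchange the C4 methoxy group, and with no stereocentre touched.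

**Step 9**
Reactants: 11 5-({[(2S,3S,4S)-5,7-bis(benzyloxy)-2-[4-(benzyloxy)phenyl]-4-methoxychroman-3-yl]methyl}sulfanyl)-1-phenyl-1H-tetrazole
Product: 12 5-({[(2S,3S,4S)-5,7-bis(benzyloxy)-2-[4-(benzyloxy)phenyl]-4-methoxychroman-3-yl]methyl}sulfonyl)-1-phenyl-1H-tetrazole
Conditions: (NH4)6Mo7O24·4H2O (10 mol %), 30% aq H2O2 (10 equiv), MeOH/THF, 0 °C to rt
Reagents that add atoms: hydrogen peroxide, OO
Why: Molybdate-catalysed peroxide oxidation of a sulfide to the sulfone, with methanol as co-solvent so that any solvolytic exchange at C4 is degenerate.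

**Step 10**
Reactants: 12 5-({[(2S,3S,4S)-5,7-bis(benzyloxy)-2-[4-(benzyloxy)phenyl]-4-methoxychroman-3-yl]methyl}sulfonyl)-1-phenyl-1H-tetrazole; 13 4-(benzyloxy)benzaldehyde
Product: 15 (2S,3S,4S)-5,7-bis(benzyloxy)-2-[4-(benzyloxy)phenyl]-3-{(E)-2-[4-(benzyloxy)phenyl]ethenyl}-4-methoxychroman, via potassiated sulfone 14 (not isolated)
Conditions: KN(SiMe3)2 (1.1 equiv), DME, −60 °C, 30 min; then 13, −60 °C to rt
Reagents that add atoms: none
Why: Julia–Kocienski olefination, in which the metallated phenyltetrazolyl sulfone adds to the non-enolisable aldehyde and Smiles rearrangement followed by loss of SO2 and tetrazolate gives the (E)-alkene, while placing the sulfone on the flavan avoids a 3-formylflavan whose α-proton would lie β to both O1 and the C4 methoxy group.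

**Step 11**
Reactants: 15 (2S,3S,4S)-5,7-bis(benzyloxy)-2-[4-(benzyloxy)phenyl]-3-{(E)-2-[4-(benzyloxy)phenyl]ethenyl}-4-methoxychroman
Product: 16 (2S,3S,4S)-5,7-bis(benzyloxy)-2-[4-(benzyloxy)phenyl]-3-{(E)-2-[4-(benzyloxy)phenyl]ethenyl}chroman-4-ol
Conditions: camphorsulfonic acid (5 mol %), THF/H2O (3:1), 0 °C to rt; NaHCO3 quench at full conversion
Reagents that add atoms: water, O
Why: SN1 solvolysis of a 2,4,6-trioxygenated benzylic ether, in which the strongly stabilised C4 cation forms under mild acid and should be captured by the large excess of water faster than it loses H3, preferentially anti to the C3 substituent, the C4 configuration being of no consequence.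

**Step 12**
Reactants: 16 (2S,3S,4S)-5,7-bis(benzyloxy)-2-[4-(benzyloxy)phenyl]-3-{(E)-2-[4-(benzyloxy)phenyl]ethenyl}chroman-4-ol
Product: 17 (2S,3R)-5,7-bis(benzyloxy)-2-[4-(benzyloxy)phenyl]-3-{(E)-2-[4-(benzyloxy)phenyl]ethenyl}chroman-4-one
Conditions: Dess–Martin periodinane (1.3 equiv), NaHCO3 (5 equiv), CH2Cl2, 0 °C to rt; deactivated silica
Reagents that add atoms: none
Why: Dess–Martin oxidation of a secondary benzylic alcohol under buffered, non-basic conditions, which spares the styrene and leaves C3 in its thermodynamically preferred 2,3-trans arrangement.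

**Step 13**
Reactants: 18 2,4-dihydroxybenzaldehyde
Product: 19 4-(benzyloxy)-2-hydroxybenzaldehyde
Conditions: BnBr (1.0 equiv), K2CO3 (1.0 equiv), acetone, rt
Reagents that add atoms: benzyl bromide, BrCc1ccccc1
Why: Regioselective Williamson etherification, since the 2-hydroxyl is chelated to the formyl group and one equivalent of benzyl bromide alkylates the more acidic 4-hydroxyl.

**Step 14**
Reactants: 19 4-(benzyloxy)-2-hydroxybenzaldehyde
Product: 20 5-(benzyloxy)-2-(dimethoxymethyl)phenol (4-benzyloxy-2-hydroxybenzaldehyde dimethyl acetal)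
Conditions: HC(OMe)3 (5 equiv), MeOH, p-TsOH·H2O (1 mol %), rt; Et3N quench, evaporation, used crude
Reagents that add atoms: trimethyl orthoformate, COC(OC)OC; methanol, CO
Why: Acid-catalysed acetalisation driven by the orthoformate as water scavenger, with a basic quench so that the acetal reaches the key step free of achiral acid.

**Step 15**
Reactants: 17 (2S,3R)-5,7-bis(benzyloxy)-2-[4-(benzyloxy)phenyl]-3-{(E)-2-[4-(benzyloxy)phenyl]ethenyl}chroman-4-one; 20 5-(benzyloxy)-2-(dimethoxymethyl)phenol
Product: 22 (2S,3R)-5,7-bis(benzyloxy)-2-[4-(benzyloxy)phenyl]-3-{(2S,3S,4S)-7-(benzyloxy)-2-[4-(benzyloxy)phenyl]-4-methoxychroman-3-yl}chroman-4-one, via unit A methoxy quinone methide 21 (not isolated)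
Conditions: 3,3'-bis(2,4,6-triisopropylphenyl)-BINOL N-triflylphosphoramide (10 mol %, the enantiomer that gives the (2S) series in unit A), 5 Å MS, PhMe, −30 °C, 20 (2.5 equiv) added over 12 h; Et3N quench
Reagents that add atoms: none
Why: The acid protonates a methoxy group of 20, methanol leaves (taken up by the sieves) and the phenol proton passes to the phosphoramidate, so the neutral (E)-α-methoxy ortho-quinone methide 21 is held by a hydrogen bond inside the chiral pocket; its methide carbon then bonds to the styrene carbon attached to C3(B) and its oxygen to the benzylic carbon in a concerted, asynchronous inverse-demand hetero-Diels–Alder reaction. The closest known reaction type is the Brønsted-acid-catalysed [4+2] cycloaddition of quinone methides from salicylaldehyde acetals or 2-hydroxybenzyl alcohols with β-substituted styrenes, including its versions with chiral BINOL phosphoric acids and N-triflyl phosphoramides. The pyran ring of unit A closes as an intermolecular [4+2] cycloaddition in which C3(A)–C4(A) runs ahead of O1(A)–C2(A), so no separate cyclisation event is involved. C2(A) and C3(A) come out trans because the addition is suprafacial on the (E)-alkene, their sense relative to C3(B) is set by the catalyst pocket and should be supported by approach past the flat C4(B) carbonyl flank instead of the C2(B) aryl flank in the rotamer with H3(B) in the alkene plane, and C4(A) follows from the endo placement of the aryl group under the (E)-oxadiene (2,4-cis) and is erased in step 16. Regioselectivity rests on the 4-benzyloxyphenyl group, which stabilises positive charge at C2(A) in the transition state. Chemoselectivity rests on the C4(B) ketone, which removes the only other acid-ionisable benzylic C–O bond and deactivates the phloroglucinol ring as a Friedel–Crafts competitor, while slow addition of 20 holds down self-condensation of 21.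

**Step 16**
Reactants: 22 (2S,3R)-5,7-bis(benzyloxy)-2-[4-(benzyloxy)phenyl]-3-{(2S,3S,4S)-7-(benzyloxy)-2-[4-(benzyloxy)phenyl]-4-methoxychroman-3-yl}chroman-4-one
Product: 23 (2S,3R)-5,7-bis(benzyloxy)-2-[4-(benzyloxy)phenyl]-3-{(2S,3R)-7-(benzyloxy)-2-[4-(benzyloxy)phenyl]-4-oxochroman-3-yl}chroman-4-one
Conditions: DDQ (1.3 equiv), CH2Cl2/pH 7 phosphate buffer (10:1), 0 °C to rt
Reagents that add atoms: water, O
Why: Oxidative cleavage of a 2,4-dialkoxybenzyl-type ether by DDQ, in which hydride abstraction from the axial C4(A)–H gives the aryl- and methoxy-stabilised carbenium ion, water adds and the hemiketal collapses to the ketone, while plain benzyl aryl ethers and the deactivated flavanone half should react much more slowly.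

**Step 17**
Reactants: 23 (2S,3R)-5,7-bis(benzyloxy)-2-[4-(benzyloxy)phenyl]-3-{(2S,3R)-7-(benzyloxy)-2-[4-(benzyloxy)phenyl]-4-oxochroman-3-yl}chroman-4-one
Product: 24 (2S,3R)-5,7-dihydroxy-3-[(2S,3R)-7-hydroxy-2-(4-hydroxyphenyl)-4-oxochroman-3-yl]-2-(4-hydroxyphenyl)chroman-4-one (target)
Conditions: H2 (1 atm), 10% Pd/C, EtOAc/MeOH (1:1), rt
Reagents that add atoms: none
Why: Hydrogenolysis of five aryl benzyl ethers over Pd/C under neutral conditions at one atmosphere, under which the flavanone carbonyls, the C2–O1 bonds and the four stereocentres should persist.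

**Compound list**

1 | 2,4,6-trihydroxybenzaldehyde | O=Cc1c(O)cc(O)cc1O | starting material
2 | 4,6-bis(benzyloxy)-2-hydroxybenzaldehyde | O=Cc1c(O)cc(OCc2ccccc2)cc1OCc1ccccc1 | intermediate
3 | 3,5-bis(benzyloxy)-2-(dimethoxymethyl)phenol | COC(OC)c1c(O)cc(OCc2ccccc2)cc1OCc1ccccc1 | intermediate
4 | (E)-4-hydroxycinnamic acid | OC(=O)/C=C/c1ccc(O)cc1 | starting material
5 | benzyl (E)-3-[4-(benzyloxy)phenyl]prop-2-enoate | O=C(OCc1ccccc1)/C=C/c1ccc(OCc2ccccc2)cc1 | intermediate
6 | (E)-3-[4-(benzyloxy)phenyl]prop-2-en-1-ol | OC/C=C/c1ccc(OCc2ccccc2)cc1 | intermediate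
7 | {[(E)-3-[4-(benzyloxy)phenyl]prop-2-en-1-yl]oxy}(tert-butyl)diphenylsilane | CC(C)(C)[Si](c1ccccc1)(c1ccccc1)OC/C=C/c1ccc(OCc2ccccc2)cc1 | intermediate
8 | (6E)-3,5-bis(benzyloxy)-6-(methoxymethylidene)cyclohexa-2,4-dien-1-one (not isolated) | CO/C=C1/C(=O)C=C(OCc2ccccc2)C=C1OCc1ccccc1 | intermediate
9 | (2S,3S,4S)-5,7-bis(benzyloxy)-2-[4-(benzyloxy)phenyl]-3-{[(tert-butyldiphenylsilyl)oxy]methyl}-4-methoxychroman | CC(C)(C)[Si](c1ccccc1)(c1ccccc1)OC[C@H]1[C@H](OC)c2c(OCc3ccccc3)cc(OCc3ccccc3)cc2O[C@@H]1c1ccc(OCc2ccccc2)cc1 | intermediate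
10 | [(2S,3S,4S)-5,7-bis(benzyloxy)-2-[4-(benzyloxy)phenyl]-4-methoxychroman-3-yl]methanol | OC[C@H]1[C@H](OC)c2c(OCc3ccccc3)cc(OCc3ccccc3)cc2O[C@@H]1c1ccc(OCc2ccccc2)cc1 | intermediate
11 | phenyltetrazolyl sulfide of 10, (2S,3S,4S) | c1ccccc1-n1nnnc1SC[C@H]1[C@H](OC)c2c(OCc3ccccc3)cc(OCc3ccccc3)cc2O[C@@H]1c1ccc(OCc2ccccc2)cc1 | intermediate
12 | phenyltetrazolyl sulfone, (2S,3S,4S) | c1ccccc1-n1nnnc1S(=O)(=O)C[C@H]1[C@H](OC)c2c(OCc3ccccc3)cc(OCc3ccccc3)cc2O[C@@H]1c1ccc(OCc2ccccc2)cc1 | intermediate
13 | 4-(benzyloxy)benzaldehyde | O=Cc1ccc(OCc2ccccc2)cc1 | starting material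
14 | potassium α-sulfonyl carbanion of 12 (not isolated) | [K+].c1ccccc1-n1nnnc1S(=O)(=O)[CH-][C@H]1[C@H](OC)c2c(OCc3ccccc3)cc(OCc3ccccc3)cc2O[C@@H]1c1ccc(OCc2ccccc2)cc1 | intermediate
15 | (2S,3S,4S)-5,7-bis(benzyloxy)-2-[4-(benzyloxy)phenyl]-3-{(E)-2-[4-(benzyloxy)phenyl]ethenyl}-4-methoxychroman | c1cc(OCc2ccccc2)ccc1/C=C/[C@H]1[C@H](OC)c2c(OCc3ccccc3)cc(OCc3ccccc3)cc2O[C@@H]1c1ccc(OCc2ccccc2)cc1 | intermediate
16 | (2S,3S,4S)-5,7-bis(benzyloxy)-2-[4-(benzyloxy)phenyl]-3-{(E)-2-[4-(benzyloxy)phenyl]ethenyl}chroman-4-ol | c1cc(OCc2ccccc2)ccc1/C=C/[C@H]1[C@H](O)c2c(OCc3ccccc3)cc(OCc3ccccc3)cc2O[C@@H]1c1ccc(OCc2ccccc2)cc1 | intermediate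
17 | (2S,3R)-5,7-bis(benzyloxy)-2-[4-(benzyloxy)phenyl]-3-{(E)-2-[4-(benzyloxy)phenyl]ethenyl}chroman-4-one | c1cc(OCc2ccccc2)ccc1/C=C/[C@H]1C(=O)c2c(OCc3ccccc3)cc(OCc3ccccc3)cc2O[C@@H]1c1ccc(OCc2ccccc2)cc1 | intermediate
18 | 2,4-dihydroxybenzaldehyde | O=Cc1ccc(O)cc1O | starting material
19 | 4-(benzyloxy)-2-hydroxybenzaldehyde | O=Cc1ccc(OCc2ccccc2)cc1O | intermediate
20 | 5-(benzyloxy)-2-(dimethoxymethyl)phenol | COC(OC)c1ccc(OCc2ccccc2)cc1O | intermediate
21 | (6E)-3-(benzyloxy)-6-(methoxymethylidene)cyclohexa-2,4-dien-1-one (not isolated) | CO/C=C1/C(=O)C=C(OCc2ccccc2)C=C1 | intermediate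
22 | (2S,3R)-5,7-bis(benzyloxy)-2-[4-(benzyloxy)phenyl]-3-{(2S,3S,4S)-7-(benzyloxy)-2-[4-(benzyloxy)phenyl]-4-methoxychroman-3-yl}chroman-4-one | CO[C@@H]1c2ccc(OCc3ccccc3)cc2O[C@H](c2ccc(OCc3ccccc3)cc2)[C@H]1[C@H]1C(=O)c2c(OCc3ccccc3)cc(OCc3ccccc3)cc2O[C@@H]1c1ccc(OCc2ccccc2)cc1 | intermediate
23 | (2S,3R)-5,7-bis(benzyloxy)-2-[4-(benzyloxy)phenyl]-3-{(2S,3R)-7-(benzyloxy)-2-[4-(benzyloxy)phenyl]-4-oxochroman-3-yl}chroman-4-one | O=C1c2ccc(OCc3ccccc3)cc2O[C@H](c2ccc(OCc3ccccc3)cc2)[C@H]1[C@H]1C(=O)c2c(OCc3ccccc3)cc(OCc3ccccc3)cc2O[C@@H]1c1ccc(OCc2ccccc2)cc1 | intermediate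
24 | (2S,3R)-5,7-dihydroxy-3-[(2S,3R)-7-hydroxy-2-(4-hydroxyphenyl)-4-oxochroman-3-yl]-2-(4-hydroxyphenyl)chroman-4-one | O=C1c2ccc(O)cc2O[C@H](c2ccc(O)cc2)[C@H]1[C@H]1C(=O)c2c(O)cc(O)cc2O[C@@H]1c1ccc(O)cc1 | target

**Step count**

Total step count: 17. Longest linear sequence: 13 steps (steps 3 to 12, then 15 to 17).

**Steps most likely to fail**

**Step 15.**
- The styrene carries a bulky, branched allylic substituent, so the cycloaddition may be slow enough for the quinone methide to condense with itself or with its own precursor.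
- The catalyst may also fail to override the weak bias of the allylic centre, which would give poor facial selectivity.
- The fallback sets out from 19 and 17 and comes back at 23.
- NaBH4 in MeOH reduces 19 to 4-(benzyloxy)-2-(hydroxymethyl)phenol F1.
- The same acid catalyst (enantiomer as required for F3) in CH2Cl2 with 4 Å MS dehydrates it to 3-(benzyloxy)-6-methylidenecyclohexa-2,4-dien-1-one F2. This quinone methide lacks both the donor effect and the bulk of the methoxy group, so it is a smaller and stronger electrophile.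
- It should add to 17 with the same regiochemistry and trans geometry to give the C4(A)-methylene flavan–flavanone F3. The facial isomers of F3 are diastereomers and can be separated by chromatography.
- The C4(A) oxygen is then introduced by C–H oxidation. DDQ in wet CH2Cl2 abstracts the benzylic hydride para to the 7-benzyloxy group, and water adds anti to the C3 substituent to give the C4(A) carbinol F4.
- Dess–Martin periodinane converts F4 into 23.

**Step 6.**
- The doubly donor-substituted quinone methide is a weak electrophile, so the addition may be slow.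
- Arylation of the phloroglucinol rings of acetal and product may intervene.
- Enantiofacial discrimination may be low on an alkene that offers the catalyst no hydrogen-bond handle.
- The fallback sets out from 3 and 7 and comes back at 10.
- An achiral acid (diphenyl phosphate, CH2Cl2, 0 °C) gives 9 as the racemate, that is together with the (2R,3R,4R)-enantiomer of 9 F5.
- Bu4NF gives 10 together with the (2R,3R,4R)-enantiomer of 10 F6.
- Acylation with (1S)-camphanic chloride, Et3N and DMAP gives the (1S)-camphanate of 10 F7 and the (1S)-camphanate of the enantiomeric alcohol F8. These are diastereomers and are separated by crystallisation or chromatography.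
- LiOH in THF/H2O cleaves F7 to enantiopure 10. Half of the material is given up in exchange for secure absolute configuration.

**Step 11.**
- After ionisation at C4(B) the cation may lose H3(B), which is allylic to the styryl group, faster than water captures it. That would destroy C3(B) by elimination into conjugation.
- The fallback sets out from 15 (with 20) and comes back at 23.
- C4(B) is left masked, and the cycloaddition is run on 15 itself with the weaker parent acid, 3,3'-bis(2,4,6-triisopropylphenyl)-BINOL hydrogen phosphate of the required handedness, at low temperature. This gives, again through 21, the (2S,3S,4S,2''S,3''S,4''S)-pentabenzyl 4,4''-dimethoxy-3,3''-biflavan F9.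
- Both methyl ethers are then hydrolysed together (camphorsulfonic acid, THF/H2O), now with no alkene next to C3(B), to give the 4,4''-diol F10.
- Dess–Martin periodinane oxidises both carbinols of F10 to give 23.
- The cost is that the activated phloroglucinol ring is present during the cycloaddition, so chemoselectivity there becomes more demanding.

**Further compounds**

F1 | step 15 | 4-(benzyloxy)-2-(hydroxymethyl)phenol | OCc1ccc(OCc2ccccc2)cc1O
F2 | step 15 | 3-(benzyloxy)-6-methylidenecyclohexa-2,4-dien-1-one | C=C1C(=O)C=C(OCc2ccccc2)C=C1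
F3 | step 15 | (2S,3R)-5,7-bis(benzyloxy)-2-[4-(benzyloxy)phenyl]-3-{(2S,3R)-7-(benzyloxy)-2-[4-(benzyloxy)phenyl]chroman-3-yl}chroman-4-one | C1c2ccc(OCc3ccccc3)cc2O[C@H](c2ccc(OCc3ccccc3)cc2)[C@H]1[C@H]1C(=O)c2c(OCc3ccccc3)cc(OCc3ccccc3)cc2O[C@@H]1c1ccc(OCc2ccccc2)cc1
F4 | step 15 | (2S,3R)-5,7-bis(benzyloxy)-2-[4-(benzyloxy)phenyl]-3-{(2S,3S,4S)-7-(benzyloxy)-2-[4-(benzyloxy)phenyl]-4-hydroxychroman-3-yl}chroman-4-one | O[C@@H]1c2ccc(OCc3ccccc3)cc2O[C@H](c2ccc(OCc3ccccc3)cc2)[C@H]1[C@H]1C(=O)c2c(OCc3ccccc3)cc(OCc3ccccc3)cc2O[C@@H]1c1ccc(OCc2ccccc2)cc1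
F5 | step 6 | (2R,3R,4R)-enantiomer of 9 | CC(C)(C)[Si](c1ccccc1)(c1ccccc1)OC[C@@H]1[C@@H](OC)c2c(OCc3ccccc3)cc(OCc3ccccc3)cc2O[C@H]1c1ccc(OCc2ccccc2)cc1
F6 | step 6 | (2R,3R,4R)-enantiomer of 10 | OC[C@@H]1[C@@H](OC)c2c(OCc3ccccc3)cc(OCc3ccccc3)cc2O[C@H]1c1ccc(OCc2ccccc2)cc1
F7 | step 6 | (1S)-camphanate of 10 | O=C(OC[C@H]1[C@H](OC)c2c(OCc3ccccc3)cc(OCc3ccccc3)cc2O[C@@H]1c1ccc(OCc2ccccc2)cc1)[C@@]12CC[C@@](C)(C(=O)O1)C2(C)C
F8 | step 6 | (1S)-camphanate of the enantiomeric alcohol F6 | O=C(OC[C@@H]1[C@@H](OC)c2c(OCc3ccccc3)cc(OCc3ccccc3)cc2O[C@H]1c1ccc(OCc2ccccc2)cc1)[C@@]12CC[C@@](C)(C(=O)O1)C2(C)C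
F9 | step 11 | (2S,3S,4S,2''S,3''S,4''S)-pentabenzyl 4,4''-dimethoxy-3,3''-biflavan | CO[C@@H]1c2ccc(OCc3ccccc3)cc2O[C@H](c2ccc(OCc3ccccc3)cc2)[C@H]1[C@H]1[C@H](OC)c2c(OCc3ccccc3)cc(OCc3ccccc3)cc2O[C@@H]1c1ccc(OCc2ccccc2)cc1
F10 | step 11 | (2S,3S,4S,2''S,3''S,4''S)-pentabenzyl 3,3''-biflavan-4,4''-diol | O[C@@H]1c2ccc(OCc3ccccc3)cc2O[C@H](c2ccc(OCc3ccccc3)cc2)[C@H]1[C@H]1[C@H](O)c2c(OCc3ccccc3)cc(OCc3ccccc3)cc2O[C@@H]1c1ccc(OCc2ccccc2)cc1
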